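The cyclopentane (C1–C5) is not cyclised directly: a cis-fused cyclobutanone (C4 carbonyl, C5, C1, C2), made by dichloroketene cycloaddition to a cycloheptene, takes up one carbon (C3) from a silyl diazomethane. Migration of the methylene C2 from C4 to C3 forms the C2–C3 bond and turns the four-membered ring into the five-membered one; elimination of the C6 silyloxy group in the same flask gives the hydroazulenone enone. The step exploits the oxygenated C4 flanked by the C3H2–C2H2 unit next to the quaternary C1. Reagent-controlled reduction, hydroboration and isopropyl addition then set C4–C6 with the trans ring fusion; the C8–C9 epoxide comes last.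

Key step: step 7

Remark: atoms carry daucane numbers (C1 methyl-bearing ring-fusion carbon, C2 and C3 the ring CH2 groups, C4 the isopropyl carbinol carbon, C5 the ring-fusion CH, C6 the carbinol CH, C7, C8 and C9 the epoxide carbons, C10), β means the face of the C1 methyl group, and 1, 2 and 19 are assumed to be purchasable.

Step 1
Reactants: 1 5-methylhex-5-en-2-one; 2 acrolein (prop-2-enal)
Product: 5 (R)-3-hydroxy-8-methylnona-1,8-dien-5-one, via diisopinocampheyl enol borinate 3 (not isolated), via boron aldolate 4 (not isolated)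
Conditions: (−)-Ipc2BCl, Et3N, Et2O, −78 °C; 2, −78 → −20 °C; H2O2, MeOH, pH 7 buffer, 0 °C
Reagents that add atoms: none
Why: Paterson boron aldol reaction: the kinetic enol borinate of the methyl ketone adds to the aldehyde through a cyclic transition state in which the isopinocampheyl ligands should direct attack to the Re face of acrolein and so set the (R)-carbinol at C6 (the (+)-reagent would be taken if the facial sense proved opposite).

Step 2
Reactants: 5 (R)-3-hydroxy-8-methylnona-1,8-dien-5-one
Product: 6 (R)-3-(tert-butyldimethylsilyloxy)-8-methylnona-1,8-dien-5-one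
Conditions: TBSCl, imidazole, DMF, 0 → 25 °C
Reagents that add atoms: tert-butyldimethylsilyl chloride, CC(C)(C)[Si](C)(C)Cl
Why: silylation of a secondary allylic alcohol with a silyl chloride; the bulky ether later shields one alkene face and then serves as the leaving group at C6.

Step 3
Reactants: 6 (R)-3-(tert-butyldimethylsilyloxy)-8-methylnona-1,8-dien-5-one
Product: 7 2-[(2R)-2-(tert-butyldimethylsilyloxy)but-3-en-1-yl]-2-(3-methylbut-3-en-1-yl)-1,3-dioxolane
Conditions: TMSOCH2CH2OTMS, TMSOTf (5 mol %), CH2Cl2, −78 → −20 °C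
Reagents that add atoms: 1,2-bis(trimethylsilyloxy)ethane, C[Si](C)(C)OCCO[Si](C)(C)C
Why: Noyori ketalisation: silyl-triflate-catalysed exchange at low temperature should convert the ketone into the dioxolane without β-elimination of the silyloxy group, masking C8 from the diazo reagent, the hydrides and the organometallics used later.

Step 4
Reactants: 7 2-[(2R)-2-(tert-butyldimethylsilyloxy)but-3-en-1-yl]-2-(3-methylbut-3-en-1-yl)-1,3-dioxolane
Product: 8 tert-butyl(dimethyl){[(7R)-9-methyl-1,4-dioxaspiro[4.6]undec-8-en-7-yl]oxy}silane (cycloheptene: C1=C5 alkene with C1 methyl; 6-OTBS; C8 ketal)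
Conditions: second-generation Grubbs catalyst (5 mol %), toluene (5 mM), 80 °C
Reagents that add atoms: none
Why: ring-closing metathesis of the vinyl group and the 1,1-disubstituted alkene closes the seven-membered ring as the trisubstituted C1=C5 alkene, driven by loss of ethylene.

Step 5
Reactants: 8 cycloheptene silyl ether
Product: 9 cis-fused dichlorocyclobutanone (C4 carbonyl on C5; CCl2 carbon C2 on C1; 1β-methyl; 5β-H; 6β-OTBS; C8 ketal)
Conditions: Cl3CCOCl, Zn–Cu couple, POCl3, Et2O, 25 °C
Reagents that add atoms: trichloroacetyl chloride, ClC(=O)C(Cl)(Cl)Cl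
Why: [2+2] cycloaddition of dichloroketene generated in situ: suprafacial addition gives the cis-fused cyclobutanone, the ketene carbonyl carbon bonds to the less substituted C5 and the CCl2 carbon to the methyl-bearing C1, and approach anti to the allylic silyl ether should set C1 (and, for the time being, C5).

Step 6
Reactants: 9 cis-fused dichlorocyclobutanone
Product: 10 cis-fused cyclobutanone (C2 now CH2; 1β-methyl; 5β-H; 6β-OTBS; C8 ketal)
Conditions: Zn–Cu couple, NH4Cl, MeOH, 25 °C
Reagents that add atoms: none
Why: reductive dechlorination of the α,α-dichloroketone through its zinc enolate leaves the stereocentres untouched and removes the chlorine atoms, which would otherwise steer the coming migration to the wrong carbon.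

Step 7
Reactants: 10 cis-fused cyclobutanone
Product: 13 (1R)-enone (C4 ketone conjugated with C5=C6; 1β-methyl; C8 ketal), via α-silyl cyclopentanone 11 (not isolated), via silyloxy cyclopentanone 12 (not isolated)
Conditions: TMSCHN2, Sc(OTf)3 (10 mol %), CH2Cl2, −78 → 0 °C; then MeOH, DBU, 25 → 40 °C
Reagents that add atoms: (trimethylsilyl)diazomethane, C[Si](C)(C)C=[N+]=[N-]
Why: Sc(OTf)3 activates the strained carbonyl C4 of 10, the diazo carbon of TMSCHN2 adds to it, and the β-oxido diazonium betaine loses N2 with 1,2-shift of the ring methylene C2 from C4 to the new carbon C3, which forms the C2–C3 bond and gives the C3-silylated cyclopentanone 11; methanol then cleaves the C–Si bond and DBU expels silanol from C6 (E1cB) to give the conjugated enone. The closest known reaction type is the Lewis-acid-catalysed diazoalkane homologation of cyclobutanones (a Tiffeneau–Demjanov-type one-carbon ring expansion). The five-membered ring is closed by ring expansion, that is by insertion of a single carbon into the four-membered ring with migration of a ring bond, not by a direct cyclisation. The step creates no stereocentre that is kept: C1 passes through unchanged because the migrating terminus is the CH2 group C2, and C5 and C6 are erased on purpose by the elimination. The selectivity needed is migration of C2 instead of C5, and it should be secured because C2 is the less substituted α-carbon while C5 is a methine carrying the electron-withdrawing C6–O group, with the bulky silyl diazomethane adding steric bias; chemoselectivity follows from the ring strain of the cyclobutanone and from the ketal that masks C8.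

Step 8
Reactants: 13 (1R)-enone
Product: 14 (1R,4S)-allylic alcohol (4β-OH; C5=C6; C8 ketal)
Conditions: (R)-2-methyl-CBS-oxazaborolidine (10 mol %), BH3·SMe2, THF, −40 °C; MeOH
Reagents that add atoms: none
Why: Corey–Bakshi–Shibata reduction: the catalyst-bound borane should deliver hydride to the α face of the C4 carbonyl (alkylidene side as the large group), a sense reinforced by approach anti to the C1 methyl, giving the temporary 4β-hydroxyl by 1,2-reduction.

Step 9
Reactants: 14 (1R,4S)-allylic alcohol
Product: 16 trans-fused diol (4β-OH; 5α-H; 6α-OH; C8 ketal), via alkylborane 15 (not isolated)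
Conditions: BH3·THF, THF, 0 → 25 °C; then NaOH, H2O2, 0 °C
Reagents that add atoms: hydrogen peroxide, OO
Why: hydroboration–oxidation: boron adds to the less substituted C6 and hydrogen to C5 in a syn fashion from the α face, anti to both the allylic C4 oxygen and the C1 methyl, and oxidation with retention should give the 6α-hydroxyl together with the 5α-hydrogen of the trans ring fusion.

Step 10
Reactants: 16 trans-fused diol
Product: 17 mono-silyl ether (6α-OTBS; 4β-OH free; 5α-H; C8 ketal)
Conditions: TBSCl, imidazole, DMF, 0 °C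
Reagents that add atoms: tert-butyldimethylsilyl chloride, CC(C)(C)[Si](C)(C)Cl
Why: silylation of the less hindered hydroxyl: the 6α-OH is flanked only by H5 on its face, whereas the 4β-OH on the cyclopentane is cis to both the C5–C6 bond and the C1 methyl.

Step 11
Reactants: 17 mono-silyl ether
Product: 18 trans-fused ketone (C4=O; 5α-H; 6α-OTBS; C8 ketal)
Conditions: Dess–Martin periodinane, NaHCO3, CH2Cl2, 25 °C
Reagents that add atoms: none
Why: Dess–Martin oxidation under buffered neutral conditions should give the ketone without epimerisation at C5 or β-elimination of the silyloxy group.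

Step 12
Reactants: 18 trans-fused ketone; 19 4-(benzyloxy)benzoyl chloride
Product: 21 tertiary ester (4β-[4-(benzyloxy)benzoyloxy]; 4α-isopropyl; 5α-H; 6α-OTBS; C8 ketal), via cerium alkoxide 20 (not isolated)
Conditions: i-PrLi, CeCl3, THF, −78 °C; then 19, −78 → 25 °C
Reagents that add atoms: isopropyllithium, [Li]C(C)C
Why: organocerium 1,2-addition (low basicity suppresses enolisation and reduction) from the α face, trans to the adjacent C5–C6 bond and anti to the C1 methyl, sets C4 with the isopropyl group α and the oxygen β, and the tertiary alkoxide is acylated in the same flask by the aroyl chloride.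

Step 13
Reactants: 21 tertiary ester with C8 ketal
Product: 22 C8 ketone (4β-aroyloxy; 4α-isopropyl; 6α-OTBS)
Conditions: PPTS, acetone/H2O, 50 °C
Reagents that add atoms: water, O
Why: acid-catalysed hydrolysis of the dioxolane; the secondary silyl ether, the benzyl ether and the hindered tertiary ester should survive pyridinium tosylate.

Step 14
Reactants: 22 C8 ketone
Product: 24 enol triflate (C8–OTf; C8=C9), via potassium enolate 23 (not isolated)
Conditions: KN(SiMe3)2, THF, −78 °C; then PhNTf2, −78 → 0 °C
Reagents that add atoms: N-phenylbis(trifluoromethanesulfonimide), O=S(=O)(N(c1ccccc1)S(=O)(=O)C(F)(F)F)C(F)(F)F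
Why: kinetic deprotonation at C9, the α-methylene remote from the silyloxy-bearing C6 and therefore less hindered and free of a β-oxygen, followed by O-sulfonylation of the enolate, fixes the double bond between C8 and C9.

Step 15
Reactants: 24 enol triflate
Product: 25 trisubstituted alkene (8-methyl; C8=C9; 6α-OTBS)
Conditions: MeZnCl, Pd(PPh3)4 (5 mol %), THF, 50 °C
Reagents that add atoms: methylzinc chloride, C[Zn]Cl
Why: Negishi cross-coupling of the enol triflate with a methylzinc reagent installs the C8 methyl group with the double bond held at C8=C9.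

Step 16
Reactants: 25 trisubstituted alkene
Product: 26 homoallylic alcohol (6α-OH; C8=C9; benzyl-protected ester)
Conditions: HF·pyridine, pyridine, THF, 0 → 25 °C
Reagents that add atoms: none
Why: fluoride-mediated desilylation under weakly acidic conditions frees the 6α-hydroxyl without generating an alkoxide that could take over the neighbouring aroyl group.

Step 17
Reactants: 26 homoallylic alcohol
Product: 27 8α,9α-epoxide with benzyl-protected phenol
Conditions: mCPBA, NaHCO3, CH2Cl2, 0 °C
Reagents that add atoms: 3-chloroperoxybenzoic acid, OOC(=O)c1cccc(Cl)c1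
Why: Prilezhaev epoxidation from the α face, opposite the C1 methyl that screens the β face and guided by hydrogen bonding to the homoallylic 6α-hydroxyl, should set C8 and C9.

Step 18
Reactants: 27 benzyl-protected epoxide
Product: 28 target CNP0264773.1
Conditions: H2 (1 atm), Pd/C, EtOAc, 25 °C
Reagents that add atoms: none
Why: hydrogenolysis of the aryl benzyl ether over Pd frees the phenol while the trialkyl epoxide and the tertiary benzoate should stay intact.

Compound list
1 | 5-methylhex-5-en-2-one | CC(=O)CCC(C)=C | starting material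
2 | acrolein (prop-2-enal) | C=CC=O | starting material
3 | diisopinocampheyl enol borinate of 1 (less substituted enolate) | C=C(CCC(C)=C)OB([C@@H]1C[C@@H]2C[C@H]([C@H]1C)C2(C)C)[C@@H]1C[C@@H]2C[C@H]([C@H]1C)C2(C)C | intermediate (not isolated)
4 | diisopinocampheylboron aldolate of 5 | C=C[C@H](OB([C@@H]1C[C@@H]2C[C@H]([C@H]1C)C2(C)C)[C@@H]1C[C@@H]2C[C@H]([C@H]1C)C2(C)C)CC(=O)CCC(C)=C | intermediate (not isolated)
5 | (R)-3-hydroxy-8-methylnona-1,8-dien-5-one | C=C[C@H](O)CC(=O)CCC(C)=C | intermediate
6 | (R)-3-(tert-butyldimethylsilyloxy)-8-methylnona-1,8-dien-5-one | C=C[C@H](O[Si](C)(C)C(C)(C)C)CC(=O)CCC(C)=C | intermediate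
7 | 2-[(2R)-2-(tert-butyldimethylsilyloxy)but-3-en-1-yl]-2-(3-methylbut-3-en-1-yl)-1,3-dioxolane | C=C[C@H](O[Si](C)(C)C(C)(C)C)CC1(CCC(C)=C)OCCO1 | intermediate
8 | tert-butyl(dimethyl){[(7R)-9-methyl-1,4-dioxaspiro[4.6]undec-8-en-7-yl]oxy}silane | CC1=C[C@H](O[Si](C)(C)C(C)(C)C)CC2(CC1)OCCO2 | intermediate
9 | cis-fused dichlorocyclobutanone: C4 ketone on C5, CCl2 (C2) on C1, 1β-methyl, 5β-H, 6β-OTBS, C8 ethylene ketal | O=C1C(Cl)(Cl)[C@]2(C)CCC3(OCCO3)C[C@@H](O[Si](C)(C)C(C)(C)C)[C@@H]21 | intermediate
10 | cis-fused cyclobutanone: as 9 with C2 = CH2 | O=C1C[C@]2(C)CCC3(OCCO3)C[C@@H](O[Si](C)(C)C(C)(C)C)[C@@H]21 | intermediate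
11 | cis-fused cyclopentan-4-one with SiMe3 on C3 (either epimer), 6β-OTBS, C8 ketal | O=C1C([Si](C)(C)C)C[C@]2(C)CCC3(OCCO3)C[C@@H](O[Si](C)(C)C(C)(C)C)[C@@H]21 | intermediate (not isolated)
12 | cis-fused cyclopentan-4-one, 1β-methyl, 5β-H, 6β-OTBS, C8 ketal | O=C1CC[C@]2(C)CCC3(OCCO3)C[C@@H](O[Si](C)(C)C(C)(C)C)[C@@H]21 | intermediate (not isolated)
13 | (1R)-enone: C4 ketone conjugated with C5=C6, 1β-methyl, C8 ethylene ketal | O=C1CC[C@]2(C)CCC3(OCCO3)CC=C21 | intermediate
14 | (1R,4S)-allylic alcohol: 4β-OH, C5=C6, C8 ketal | O[C@H]1CC[C@]2(C)CCC3(OCCO3)CC=C21 | intermediate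
15 | alkylborane: BH2 on C6 (α), boryl on the 4β-oxygen, 5α-H | [BH2]O[C@H]1CC[C@]2(C)CCC3(OCCO3)C[C@H]([BH2])[C@H]21 | intermediate (not isolated)
16 | trans-fused diol: 4β-OH, 5α-H, 6α-OH, C8 ketal | O[C@H]1CC[C@]2(C)CCC3(OCCO3)C[C@H](O)[C@H]21 | intermediate
17 | 6α-O-TBS ether of 16 (4β-OH free) | O[C@H]1CC[C@]2(C)CCC3(OCCO3)C[C@H](O[Si](C)(C)C(C)(C)C)[C@H]21 | intermediate
18 | trans-fused ketone: C4=O, 5α-H, 6α-OTBS, C8 ketal | O=C1CC[C@]2(C)CCC3(OCCO3)C[C@H](O[Si](C)(C)C(C)(C)C)[C@H]21 | intermediate
19 | 4-(benzyloxy)benzoyl chloride | O=C(Cl)c1ccc(OCc2ccccc2)cc1 | starting material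
20 | dichlorocerium alkoxide: 4β-O–CeCl2, 4α-isopropyl, 5α-H, 6α-OTBS, C8 ketal | CC(C)[C@]1(O[Ce](Cl)Cl)CC[C@]2(C)CCC3(OCCO3)C[C@H](O[Si](C)(C)C(C)(C)C)[C@H]21 | intermediate (not isolated)
21 | tertiary ester: 4β-[4-(benzyloxy)benzoyloxy], 4α-isopropyl, 5α-H, 6α-OTBS, C8 ketal | CC(C)[C@]1(OC(=O)c2ccc(OCc3ccccc3)cc2)CC[C@]2(C)CCC3(OCCO3)C[C@H](O[Si](C)(C)C(C)(C)C)[C@H]21 | intermediate
22 | C8 ketone: as 21 with C8=O | CC(C)[C@]1(OC(=O)c2ccc(OCc3ccccc3)cc2)CC[C@]2(C)CCC(=O)C[C@H](O[Si](C)(C)C(C)(C)C)[C@H]21 | intermediate
23 | potassium enolate of 22 (C8–O−, C8=C9) | CC(C)[C@]1(OC(=O)c2ccc(OCc3ccccc3)cc2)CC[C@]2(C)CC=C([O-])C[C@H](O[Si](C)(C)C(C)(C)C)[C@H]21.[K+] | intermediate (not isolated)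
24 | enol triflate: C8–OTf, C8=C9 | CC(C)[C@]1(OC(=O)c2ccc(OCc3ccccc3)cc2)CC[C@]2(C)CC=C(OS(=O)(=O)C(F)(F)F)C[C@H](O[Si](C)(C)C(C)(C)C)[C@H]21 | intermediate
25 | alkene: 8-methyl, C8=C9, 6α-OTBS | CC(C)[C@]1(OC(=O)c2ccc(OCc3ccccc3)cc2)CC[C@]2(C)CC=C(C)C[C@H](O[Si](C)(C)C(C)(C)C)[C@H]21 | intermediate
26 | homoallylic alcohol: as 25 with 6α-OH | CC(C)[C@]1(OC(=O)c2ccc(OCc3ccccc3)cc2)CC[C@]2(C)CC=C(C)C[C@H](O)[C@H]21 | intermediate
27 | 8α,9α-epoxide with benzyl-protected phenol | CC(C)[C@]1(OC(=O)c2ccc(OCc3ccccc3)cc2)CC[C@]2(C)C[C@@H]3O[C@]3(C)C[C@H](O)[C@H]21 | intermediate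
28 | CNP0264773.1: 4β-(4-hydroxybenzoyloxy)-8α,9α-epoxydaucan-6α-ol (1β-methyl, 4α-isopropyl, 5α-H) | CC(C)[C@]1(OC(=O)c2ccc(O)cc2)CC[C@]2(C)C[C@@H]3O[C@]3(C)C[C@H](O)[C@H]21 | target

Total step count: 18. Longest linear sequence: 18 steps (1 → 28).

Steps most likely to fail

Step 7: the 1,2-shift may be misdirected (migration of the ring-fusion carbon C5 instead of C2), or the ketal may be lost to the Lewis acid during the homologation. The fallback sets out from 10 and comes back at 13. Ethyl diazoacetate with BF3·OEt2 (CH2Cl2, −78 °C) should give the ring-expanded β-keto ester F1 (ethoxycarbonyl on C3) by shift of the less substituted C2, the course that acceptor-substituted diazo esters are known to favour. LiCl in wet DMSO at 140 °C then removes the ester group (Krapcho dealkoxycarbonylation), and DBU in the same pot eliminates the C6 silanol to give 13.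

Step 5: the cycloaddition may be sluggish on the oxygen-deactivated alkene, facial discrimination on the flexible seven-membered ring may be poor, or the zinc salts may erode the ketal. The fallback sets out from 8 and comes back at 10. The keteniminium salt made from N,N-dimethylacetamide, Tf2O and 2,4,6-collidine (ClCH2CH2Cl, reflux) should add across C1=C5 with the same regiochemistry to give the cyclobutaniminium triflate F2. Hydrolysis with aqueous NaHCO3 gives 10 directly, so step 6 is not needed; the larger cationic ketene equivalent should feel the silyl ether more strongly.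

Step 12: the secondary organometallic may reduce or enolise the hindered ketone, and acylation of the very hindered tertiary alkoxide may stay incomplete. The fallback sets out from 18 and comes back at 21. CH2=C(CH3)MgBr with CeCl3, which has no β-hydrogen to transfer, should give the tertiary isopropenyl carbinol F3. Deprotonation with KN(SiMe3)2 and acylation with 19 as a separate operation gives the isopropenyl ester F4. H2 with RhCl(PPh3)3 then saturates the 1,1-disubstituted alkene without hydrogenolysis of the benzyl ether and gives 21.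

Further compounds
F1 | step 7 | ring-expanded β-keto ester: cis-fused cyclopentan-4-one with CO2Et on C3, 6β-OTBS, C8 ketal | O=C1C(C(=O)OCC)C[C@]2(C)CCC3(OCCO3)C[C@@H](O[Si](C)(C)C(C)(C)C)[C@@H]21
F2 | step 5 | cis-fused N,N-dimethylcyclobutaniminium triflate (C4=N+Me2), 6β-OTBS, C8 ketal | C[N+](C)=C1C[C@]2(C)CCC3(OCCO3)C[C@@H](O[Si](C)(C)C(C)(C)C)[C@@H]21.[O-]S(=O)(=O)C(F)(F)F
F3 | step 12 | tertiary isopropenyl carbinol: 4β-OH, 4α-isopropenyl, 5α-H, 6α-OTBS, C8 ketal | C=C(C)[C@]1(O)CC[C@]2(C)CCC3(OCCO3)C[C@H](O[Si](C)(C)C(C)(C)C)[C@H]21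
F4 | step 12 | isopropenyl ester: 4β-[4-(benzyloxy)benzoyloxy], 4α-isopropenyl, 5α-H, 6α-OTBS, C8 ketal | C=C(C)[C@]1(OC(=O)c2ccc(OCc3ccccc3)cc2)CC[C@]2(C)CCC3(OCCO3)C[C@H](O[Si](C)(C)C(C)(C)C)[C@H]21
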